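The numbers of this flask stand for no real mixture; no experiment stands behind them.

With the over-reaction constant 1.1 M⁻¹ s⁻¹, the half-life of target by that step alone, at Sunday's charges, is 140 s, longer than the run of 40 s, so on Sunday's I reckon the over-reaction as a small correction on what the chain leaves.

    2 initiating radical → ended chains B (k1 = 2 × 10⁸ M⁻¹ s⁻¹)
    reagent + target → over-reaction product (k2 = 1.1 M⁻¹ s⁻¹)
    initiator → 2 initiating radical (k3 = 0.0089 s⁻¹)
    2 chain carrier → ended chains A (k4 = 9.8 × 10⁶ M⁻¹ s⁻¹)
    substrate + initiating radical → chain carrier (k5 = 3.5 × 10⁶ M⁻¹ s⁻¹)
    reagent + chain carrier → target + initiating radical (k6 = 7.5 × 10⁵ M⁻¹ s⁻¹)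

the same everywhere: substrate 0.018 M; initiator 5 mol%; time 40 s

| run | reagent |
|---|---|
| Sunday's | 0.250 equiv |
| Monday's | 0.500 equiv |
| Tuesday's | 1.00 equiv |
| Saturday's | 2.00 equiv |

- percentages count the substrate that a species holds: one ended chains A counts as two
- two of one species on the left: rate k times its square, two consumed each time
- "hardly changes" means that all values lie within two and a half points (for a concentration: within two and a half percent of the largest)
- run time (Sunday's): 40 s

* amount of target at the end, in percent of the substrate charged for Sunday's, Monday's, Tuesday's, Saturday's, in this order
* how that number moves from the first to the last of them (rises, then falls / falls, then rises / rises all the way / hardly changes / falls all the way)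

Each turn of the chain spends one reagent and one substrate and makes one target. On Sunday's and Monday's the reagent is the limiting reagent, so I expect target near its charge. On Tuesday's, with equal charges, I expect target near the whole substrate.

Saturday's chain should use up the substrate and leave target and reagent both near 0.018 M. These two then go one for one and stay equal, so target falls at k times its square, where k is the over-reaction constant. Two times matter: the run, 40 s, and the over-reaction time τ = 50.5 s, the reciprocal of k times the substrate's charge, in which equal amounts of target and reagent fall to half. After a time t, the share of target left is one divided by (one plus t/τ). Here t/τ is 0.792, so Saturday's ends at 0.558 of the substrate charged. Sunday's share of the substrate is 25.0%, so from that share, up to the whole substrate on Tuesday's and down to Saturday's, I expect a row that rises, then falls.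

The forecast gives 24.9%, 49.2%, 96% and 56.5%, a row that rises, then falls, with Saturday's reagent left to “over-react with the target in a slow second-order loss”.

The flasks give 24.8%, 49.3%, 96.2% and 56.3%, a row that rises, then falls. At the end of Saturday's, over-reaction product stands at 43.7% of the substrate charged. Carried on to 400 s, τ puts Saturday's target at 11.2%, and the flask then holds 11.2%. On Sunday's, reagent has a half-life of 1.0 s at 1.26 s. Taking that half-life as lasting through the chain, τ and the square of the target share give 0.0911% of over-reaction product, and Sunday's flask holds 0.0919%.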